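**Retrosynthetic overview**

1. The seven-membered depsidone lactone (ring D) is closed last, at the ester bond C(=O)–O(C7), from a seco acid. Before it, the diaryl ether C6–O–aryl is made by SNAr of a chromanone phenol (rings B/C) on a 2-fluoro-3-formylbenzoate (ring A, from 2,6-difluoro-4-methylbenzaldehyde).
2. The pyranone (ring C: O1, C2Me2, C3H2, C4=O, C4a, C8a) is not closed as a six-membered ring. It comes from the five-membered tetrahydrofuran-3-one ring of a 1-oxaspiro[4.5]deca-6,9-diene-4,8-dione by an acid-mediated dienone–phenol 1,2-acyl shift (ring expansion 5 → 6). The same step aromatises ring B and leaves the C6 hydroxyl as the only free phenol.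
3. Enabling feature: in ring B the carbon bearing the pyran oxygen (C8a) is para to the carbon bearing the diaryl-ether oxygen (C6) and ortho to C4a, which carries the ketone carbon C4. C8a can therefore be the sp3 spiro carbon (bearing both O1 and C4) of a cyclohexadienone whose carbonyl is C6, and C4 only has to move from C8a to C4a.
4. The spiro dienone comes from a para-acyl phenol with a tertiary β-hydroxyl by oxidative dearomatising spiroetherification. That phenol comes from 3-methylcatechol (benzylation, para-iodination, Stille acetylation, aldol with acetone).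
5. Ring order: A and B are bought as benzenes; then the spiro furanone; then pyranone C by ring expansion; dioxepinone D last.

Key step: step 6

Remark: 3-methylcatechol and 2,6-difluoro-4-methylbenzaldehyde are taken as commercial. The spiro carbon of 7 is a stereocentre that is formed racemic and erased in step 6, so the achiral target needs no stereocontrol.

**Route**

Step 1
Reactants: 1 3-methylbenzene-1,2-diol
Product: 2 2-(benzyloxy)-6-methylphenol
Conditions: BnBr (1.0 equiv), K2CO3, acetone, reflux
Reagents that add atoms: benzyl bromide, BrCc1ccccc1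
Why: Williamson ether synthesis; the hydroxyl remote from the methyl group is the more acidic and less hindered one, so mono-O-benzylation should occur mainly there (minor regioisomer and dibenzyl ether removed by chromatography).

Step 2
Reactants: 2 2-(benzyloxy)-6-methylphenol
Product: 3 2-(benzyloxy)-4-iodo-6-methylphenol
Conditions: NIS, TsOH (cat.), MeCN, 0 °C → rt
Reagents that add atoms: N-iodosuccinimide, O=C1CCC(=O)N1I
Why: Electrophilic aromatic iodination; both ortho positions of the phenol are substituted, so the strongly para-directing free hydroxyl should send iodine to C4.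

Step 3
Reactants: 3 2-(benzyloxy)-4-iodo-6-methylphenol
Product: 5 1-[3-(benzyloxy)-4-hydroxy-5-methylphenyl]ethan-1-one, via enol ether 4 (not isolated)
Conditions: tributyl(1-ethoxyvinyl)stannane, PdCl2(PPh3)2 (cat.), toluene, 100 °C; then 1 M HCl, THF, rt
Reagents that add atoms: tributyl(1-ethoxyvinyl)stannane, CCCC[Sn](CCCC)(CCCC)C(=C)OCC; water, O
Why: Stille coupling of the aryl iodide with an acetyl-anion equivalent followed by acid hydrolysis of the enol ether is a dependable route to an aryl methyl ketone and tolerates the free phenol and the benzyl ether.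

Step 4
Reactants: 5 1-[3-(benzyloxy)-4-hydroxy-5-methylphenyl]ethan-1-one
Product: 6 1-[3-(benzyloxy)-4-hydroxy-5-methylphenyl]-3-hydroxy-3-methylbutan-1-one
Conditions: LDA (2.2 equiv), THF, −78 °C; acetone, −78 °C; AcOH quench at −78 °C
Reagents that add atoms: acetone, CC(C)=O
Why: Directed aldol addition; the phenoxide/ketone-enolate dianion adds to acetone at low temperature, and cold protonation should prevent retro-aldol reaction and dehydration.

Step 5
Reactants: 6 1-[3-(benzyloxy)-4-hydroxy-5-methylphenyl]-3-hydroxy-3-methylbutan-1-one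
Product: 7 rac-7-(benzyloxy)-2,2,9-trimethyl-1-oxaspiro[4.5]deca-6,9-diene-4,8-dione
Conditions: PhI(OAc)2 (1.1 equiv), (CF3)2CHOH, 0 °C, short reaction time; NaHCO3 work-up
Reagents that add atoms: none
Why: Oxidative dearomatising spiroetherification with a λ3-iodane; the tertiary hydroxyl, held close by the gem-dimethyl group, should capture the para carbon of the oxidised phenol through a five-membered transition state, as a phenolic oxygen does in the oxidation of hydroxybenzophenones to spiro-coumaranone dienones; the spiro stereocentre forms racemic and is not a stereocentre of the target.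

Step 6
Reactants: 7 rac-7-(benzyloxy)-2,2,9-trimethyl-1-oxaspiro[4.5]deca-6,9-diene-4,8-dione
Product: 8 7-(benzyloxy)-6-hydroxy-2,2,5-trimethyl-2,3-dihydro-4H-chromen-4-one
Conditions: CF3CO2H/CH2Cl2 (1:4), 0 °C → rt
Reagents that add atoms: none
Why: Protonation of the dienone carbonyl (C8 of the spiro numbering) gives a hydroxy-pentadienyl cation; the ketone carbon C4 then shifts with its bonding pair from the spiro carbon C5 to the neighbouring ring CH (C10), which turns the five-membered furanone into the six-membered pyranone, and loss of the proton from C10 aromatises the carbocycle to the phenol. The closest known reaction is the acid-mediated dienone–phenol rearrangement of spiro-coumaranone cyclohexadienones (grisadienediones) to xanthones, in which an acyl group migrates in the same way; acyl groups are among the best migrating groups in this rearrangement, and here the cation left at C5 is an oxocarbenium ion stabilised by the ring oxygen. No ring is closed by cyclisation: the pyranone arises by 1,2-C-to-C acyl shift (ring expansion 5 → 6) and the benzene ring by deprotonation. No stereocentre is formed, and the stereogenic spiro carbon of 7 becomes sp2. The step needs migration to C10 (next to the methyl-bearing C9) and not to C6 (next to the benzyloxy-bearing C7): the benzyloxy group sits on the central carbon of the C8–C7–C6 allyl-cation arm, where it cannot donate by resonance and withdraws inductively, whereas the methyl group on C9 supports positive charge at C10, so C10 should be the migration terminus. The carbonyl oxygen of the dienone becomes the free C6 hydroxyl while the C7 oxygen stays benzylated, so the two catechol oxygens leave this step already differentiated for the depsidone.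

Step 7
Reactants: 9 2,6-difluoro-4-methylbenzaldehyde
Product: 10 2-(dimethoxymethyl)-1,3-difluoro-5-methylbenzene
Conditions: HC(OMe)3, MeOH, TsOH (cat.), rt
Reagents that add atoms: trimethyl orthoformate, COC(OC)OC
Why: Acid-catalysed acetalisation masks the aldehyde against the organolithium of the next step.

Step 8
Reactants: 10 2-(dimethoxymethyl)-1,3-difluoro-5-methylbenzene
Product: 13 benzyl 2,4-difluoro-3-formyl-6-methylbenzoate, via aryllithium 11 (not isolated), via acetal ester 12 (not isolated)
Conditions: s-BuLi, THF, −78 °C; cannulation into BnOCOCl (1.5 equiv), THF, −78 °C; then 2 M HCl, THF, rt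
Reagents that add atoms: benzyl chloroformate, O=C(Cl)OCc1ccccc1; water, O
Why: Fluorine-directed ortho-lithiation at the only kind of ring C–H (the two are equivalent, each flanked by F and CH3), acylation of the aryllithium by inverse addition to the chloroformate, and acetal hydrolysis on acidic work-up.

Step 9
Reactants: 13 benzyl 2,4-difluoro-3-formyl-6-methylbenzoate
Product: 14 benzyl 4-(benzyloxy)-2-fluoro-3-formyl-6-methylbenzoate
Conditions: BnOH (1.05 equiv), K2CO3, DMF, 0 °C → rt
Reagents that add atoms: benzyl alcohol, OCc1ccccc1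
Why: Nucleophilic aromatic substitution; the C4 fluoride (ortho to CHO, para to the ester, flanked on one side only) should react before the doubly flanked C2 fluoride, and the new alkoxy group then slows a second substitution.

Step 10
Reactants: 8 7-(benzyloxy)-6-hydroxy-2,2,5-trimethyl-2,3-dihydro-4H-chromen-4-one; 14 benzyl 4-(benzyloxy)-2-fluoro-3-formyl-6-methylbenzoate
Product: 15 benzyl 4-(benzyloxy)-2-{[7-(benzyloxy)-2,2,5-trimethyl-4-oxo-3,4-dihydro-2H-chromen-6-yl]oxy}-3-formyl-6-methylbenzoate
Conditions: K2CO3, DMF, 80–90 °C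
Reagents that add atoms: none
Why: Nucleophilic aromatic substitution of the remaining fluoride, activated by the ortho-formyl and ortho-ester groups, by the C6 phenoxide; the benzyl ether on the C7 oxygen fixes which oxygen becomes the ether and which the ester.

Step 11
Reactants: 15 benzyl 4-(benzyloxy)-2-{[7-(benzyloxy)-2,2,5-trimethyl-4-oxo-3,4-dihydro-2H-chromen-6-yl]oxy}-3-formyl-6-methylbenzoate
Product: 16 3-formyl-4-hydroxy-2-[(7-hydroxy-2,2,5-trimethyl-4-oxo-3,4-dihydro-2H-chromen-6-yl)oxy]-6-methylbenzoic acid
Conditions: H2 (1 atm), 10% Pd/C, EtOAc, rt, monitored closely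
Reagents that add atoms: none
Why: Catalytic hydrogenolysis cleaves the two benzyl ethers and the benzyl ester in one operation, while the hindered, hydrogen-bonded aryl aldehyde and the aryl ketone should survive at 1 atm in ethyl acetate.

Step 12
Reactants: 16 3-formyl-4-hydroxy-2-[(7-hydroxy-2,2,5-trimethyl-4-oxo-3,4-dihydro-2H-chromen-6-yl)oxy]-6-methylbenzoic acid
Product: 17 Mollicellin A
Conditions: DCC, CH2Cl2 (high dilution), rt
Reagents that add atoms: none
Why: Carbodiimide lactonisation closes the seven-membered depsidone ring by attack of the C7 phenol on the O-acylisourea, the usual end game for depsidones; the other phenol is para to the carboxyl group on the same ring and cannot reach it.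

**Compound list**

1 | 3-methylbenzene-1,2-diol (3-methylcatechol) | Cc1cccc(O)c1O | starting material
2 | 2-(benzyloxy)-6-methylphenol | Cc1cccc(OCc2ccccc2)c1O | intermediate
3 | 2-(benzyloxy)-4-iodo-6-methylphenol | Cc1cc(I)cc(OCc2ccccc2)c1O | intermediate
4 | 2-(benzyloxy)-4-(1-ethoxyethenyl)-6-methylphenol | CCOC(=C)c1cc(C)c(O)c(OCc2ccccc2)c1 | intermediate (not isolated)
5 | 1-[3-(benzyloxy)-4-hydroxy-5-methylphenyl]ethan-1-one | CC(=O)c1cc(C)c(O)c(OCc2ccccc2)c1 | intermediate
6 | 1-[3-(benzyloxy)-4-hydroxy-5-methylphenyl]-3-hydroxy-3-methylbutan-1-one | CC(C)(O)CC(=O)c1cc(C)c(O)c(OCc2ccccc2)c1 | intermediate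
7 | rac-7-(benzyloxy)-2,2,9-trimethyl-1-oxaspiro[4.5]deca-6,9-diene-4,8-dione (racemic at the spiro carbon) | CC1(C)CC(=O)C2(O1)C=C(C)C(=O)C(OCc1ccccc1)=C2 | intermediate
8 | 7-(benzyloxy)-6-hydroxy-2,2,5-trimethyl-2,3-dihydro-4H-chromen-4-one | CC1(C)CC(=O)c2c(C)c(O)c(OCc3ccccc3)cc2O1 | intermediate
9 | 2,6-difluoro-4-methylbenzaldehyde | Cc1cc(F)c(C=O)c(F)c1 | starting material
10 | 2-(dimethoxymethyl)-1,3-difluoro-5-methylbenzene | COC(OC)c1c(F)cc(C)cc1F | intermediate
11 | [3-(dimethoxymethyl)-2,4-difluoro-6-methylphenyl]lithium | [Li]c1c(C)cc(F)c(C(OC)OC)c1F | intermediate (not isolated)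
12 | benzyl 3-(dimethoxymethyl)-2,4-difluoro-6-methylbenzoate | COC(OC)c1c(F)cc(C)c(C(=O)OCc2ccccc2)c1F | intermediate (not isolated)
13 | benzyl 2,4-difluoro-3-formyl-6-methylbenzoate | Cc1cc(F)c(C=O)c(F)c1C(=O)OCc1ccccc1 | intermediate
14 | benzyl 4-(benzyloxy)-2-fluoro-3-formyl-6-methylbenzoate | Cc1cc(OCc2ccccc2)c(C=O)c(F)c1C(=O)OCc1ccccc1 | intermediate
15 | benzyl 4-(benzyloxy)-2-{[7-(benzyloxy)-2,2,5-trimethyl-4-oxo-3,4-dihydro-2H-chromen-6-yl]oxy}-3-formyl-6-methylbenzoate | Cc1cc(OCc2ccccc2)c(C=O)c(Oc2c(C)c3C(=O)CC(C)(C)Oc3cc2OCc2ccccc2)c1C(=O)OCc1ccccc1 | intermediate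
16 | 3-formyl-4-hydroxy-2-[(7-hydroxy-2,2,5-trimethyl-4-oxo-3,4-dihydro-2H-chromen-6-yl)oxy]-6-methylbenzoic acid | Cc1cc(O)c(C=O)c(Oc2c(C)c3C(=O)CC(C)(C)Oc3cc2O)c1C(=O)O | intermediate
17 | Mollicellin A | Cc1cc(O)c(C=O)c2c1C(=O)Oc1cc3c(c(C)c1O2)C(=O)CC(C)(C)O3 | target

**Step count and risks**

Total step count: 12. Longest linear sequence: 9 steps (steps 1–6, then 10–12); steps 7–9 form the second branch.

Steps most likely to fail:

1. Step 5. The para-acyl group makes the ipso carbon a poor acceptor. The oxidised phenol may instead be captured at the benzyloxy-bearing ortho carbon, with loss of the benzyl group towards an ortho-quinone. The 4-acyl dienone may also be deacylated by nucleophiles with re-aromatisation. Fallback (sets out from 6, returns at 7): the ketone is taken out of conjugation before the oxidation. Compound 6 is reduced with NaBH4 (MeOH, 0 °C) to 1-[3-(benzyloxy)-4-hydroxy-5-methylphenyl]-3-methylbutane-1,3-diol F1. The now electron-rich para-alkyl phenol is spirocyclised with PhI(OAc)2 in (CF3)2CHOH to 7-(benzyloxy)-4-hydroxy-2,2,9-trimethyl-1-oxaspiro[4.5]deca-6,9-dien-8-one F2 (a mixture of diastereomers, which does not matter). Dess–Martin oxidation of the carbinol then gives 7.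

2. Step 10. Substitution may be slow, because a fluoride flanked on both sides must be displaced by a phenoxide that is itself flanked on both sides. Base-induced aldol condensation of the chromanone CH2 with the aldehyde, or cleavage of the benzyl ester, could then take over. Fallback (sets out from 8 and 14, returns at 17): the ester is made first and the hindered C–O bond is closed intramolecularly. Compound 8 is hydrogenolysed (H2, Pd/C, EtOAc) to 6,7-dihydroxy-2,2,5-trimethyl-2,3-dihydro-4H-chromen-4-one F6. The benzyl ester of 14 is cleaved alone by hydrogenolysis in the presence of 2,2'-bipyridyl, which spares phenolic benzyl ethers, to give 4-(benzyloxy)-2-fluoro-3-formyl-6-methylbenzoic acid F7. Carbodiimide coupling (DCC, cat. DMAP, CH2Cl2, 0 °C) should acylate F6 at the C7 hydroxyl, the less hindered and more acidic one (para to the ketone), to give 6-hydroxy-2,2,5-trimethyl-4-oxo-3,4-dihydro-2H-chromen-7-yl 4-(benzyloxy)-2-fluoro-3-formyl-6-methylbenzoate F8. Cs2CO3 in DMSO at rt then closes the diaryl ether by intramolecular SNAr to O-benzyl mollicellin A F9; the temperature is kept low to hold back acyl migration between the two catechol oxygens. Hydrogenolysis of F9 gives 17.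

3. Step 6. Regiocontrol of the acyl shift may be poor, with partial migration to C6 (the benzyloxy side) giving the isomeric chromanone. Fallback (sets out from 7, returns at 16): C6 is blocked. Compound 7 is brominated at the enol-ether carbon C6 (Br2, CH2Cl2, −78 °C, then Et3N; addition–elimination as known for 2-alkoxy enones) to 7-(benzyloxy)-6-bromo-2,2,9-trimethyl-1-oxaspiro[4.5]deca-6,9-diene-4,8-dione F3. Only C10 then carries the hydrogen needed for aromatisation, so the same acid treatment should give 7-(benzyloxy)-8-bromo-6-hydroxy-2,2,5-trimethyl-2,3-dihydro-4H-chromen-4-one F4. SNAr with 14 as in step 10 gives benzyl 4-(benzyloxy)-2-{[7-(benzyloxy)-8-bromo-2,2,5-trimethyl-4-oxo-3,4-dihydro-2H-chromen-6-yl]oxy}-3-formyl-6-methylbenzoate F5. Hydrogenolysis with NaOAc added (H2, Pd/C) removes the bromine together with the three benzyl groups and gives 16.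

Further compounds
F1 | step 5 | 1-[3-(benzyloxy)-4-hydroxy-5-methylphenyl]-3-methylbutane-1,3-diol | CC(C)(O)CC(O)c1cc(C)c(O)c(OCc2ccccc2)c1
F2 | step 5 | 7-(benzyloxy)-4-hydroxy-2,2,9-trimethyl-1-oxaspiro[4.5]deca-6,9-dien-8-one | CC1(C)CC(O)C2(O1)C=C(C)C(=O)C(OCc1ccccc1)=C2
F3 | step 6 | 7-(benzyloxy)-6-bromo-2,2,9-trimethyl-1-oxaspiro[4.5]deca-6,9-diene-4,8-dione | CC1(C)CC(=O)C2(O1)C=C(C)C(=O)C(OCc1ccccc1)=C2Br
F4 | step 6 | 7-(benzyloxy)-8-bromo-6-hydroxy-2,2,5-trimethyl-2,3-dihydro-4H-chromen-4-one | CC1(C)CC(=O)c2c(C)c(O)c(OCc3ccccc3)c(Br)c2O1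
F5 | step 6 | benzyl 4-(benzyloxy)-2-{[7-(benzyloxy)-8-bromo-2,2,5-trimethyl-4-oxo-3,4-dihydro-2H-chromen-6-yl]oxy}-3-formyl-6-methylbenzoate | Cc1cc(OCc2ccccc2)c(C=O)c(Oc2c(C)c3C(=O)CC(C)(C)Oc3c(Br)c2OCc2ccccc2)c1C(=O)OCc1ccccc1
F6 | step 10 | 6,7-dihydroxy-2,2,5-trimethyl-2,3-dihydro-4H-chromen-4-one | CC1(C)CC(=O)c2c(C)c(O)c(O)cc2O1
F7 | step 10 | 4-(benzyloxy)-2-fluoro-3-formyl-6-methylbenzoic acid | Cc1cc(OCc2ccccc2)c(C=O)c(F)c1C(=O)O
F8 | step 10 | 6-hydroxy-2,2,5-trimethyl-4-oxo-3,4-dihydro-2H-chromen-7-yl 4-(benzyloxy)-2-fluoro-3-formyl-6-methylbenzoate | Cc1cc(OCc2ccccc2)c(C=O)c(F)c1C(=O)Oc1cc2OC(C)(C)CC(=O)c2c(C)c1O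
F9 | step 10 | O-benzyl mollicellin A | Cc1cc(OCc2ccccc2)c(C=O)c2c1C(=O)Oc1cc3c(c(C)c1O2)C(=O)CC(C)(C)O3
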